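The cyclohexenone ring is numbered C1 (ketone), C2 (dienyl carbon), C3 (hydroxymethyl carbon), C4 and C5 (carbinols), C6 (side-chain carbon). Its C2=C3 double bond stands between two oxygen-bearing carbons, C1 and C4. It is therefore read as an internal alkyne that acts as a cis-vicinal vinyl dianion toward the 1,4-dicarbonyl chain C4–C5–C6–C1, which is allylated L-malic acid. In the key step a divalent-titanium complex of a silylated dec-4-en-2-yne-1,9-diol takes up a malate-derived formyl ester. Aldehyde insertion makes C3–C4 and sets C4; acyl substitution at the methyl ester makes C1–C2, closes the ring and delivers the enone. Both precursors are acyclic.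

Key step: step 10

Remark: the ring numbering above is used throughout; compounds 1, 2, 5, 9, 10 and 17 are taken as commercial.

Step 1
Reactants: 1 dimethyl (S)-malate; 2 allyl bromide
Product: 4 dimethyl (2S,3R)-3-allyl-2-hydroxybutanedioate, via dilithio alkoxide enolate 3 (not isolated)
Conditions: LiHMDS (2.2 equiv), THF, −78 °C; then 2, −78 to −10 °C
Reagents that add atoms: none
Why: Fráter–Seebach alkylation: allyl bromide should attack the lithium-chelated alkoxide enolate 3 on the face away from the ester substituent of the chelate ring, giving the anti (2S,3R) product and so setting C6 from the malate centre C5.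

Step 2
Reactants: 4 dimethyl (2S,3R)-3-allyl-2-hydroxybutanedioate; 5 tert-butyl methacrylate
Product: 6 dimethyl (2S,3R)-3-[(2E)-4-tert-butoxy-3-methyl-4-oxobut-2-enyl]-2-hydroxybutanedioate
Conditions: second-generation Hoveyda–Grubbs catalyst RuCl2(H2IMes)(=CH-C6H4-2-OiPr) (5 mol %), 5 (5 equiv), CH2Cl2, 40 °C
Reagents that add atoms: none
Why: Olefin cross metathesis of a terminal alkene with an excess of an electron-poor 1,1-disubstituted alkene that does not homodimerise should give the trisubstituted enoate, with E favoured because chain and ester avoid each other in the ruthenacyclobutane.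

Step 3
Reactants: 6 hydroxy triester
Product: 7 dimethyl (2S,3R)-3-[(2E)-4-tert-butoxy-3-methyl-4-oxobut-2-enyl]-2-(triethylsilyloxy)butanedioate
Conditions: TESCl, imidazole, CH2Cl2, 0 °C to rt
Reagents that add atoms: chlorotriethylsilane CC[Si](Cl)(CC)CC
Why: Standard silylation of a secondary alcohol; the non-chelating triethylsilyl ether is chosen for the facial control in step 10 and for its easy acid cleavage in step 11.

Step 4
Reactants: 7 silyloxy triester
Product: 8 1-tert-butyl 6-methyl (2E,5R)-2-methyl-5-[(1S)-2-oxo-1-(triethylsilyloxy)ethyl]hex-2-enedioate (formyl ester; CHO = C4, CO2Me = C1)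
Conditions: iBu2AlH (1.05 equiv), CH2Cl2, −78 °C; aq Rochelle salt
Reagents that add atoms: none
Why: Partial ester reduction through an aluminium hemiacetal that is stable at −78 °C; the ester next to the silyloxy carbon is inductively the most electrophilic, the other methyl ester lacks this activation and is α-branched, and the tert-butyl enoate is hindered and conjugated.

Step 5
Reactants: 9 (4-bromobut-1-ynyl)trimethylsilane; 10 (R)-propylene oxide
Product: 12 (R)-7-(trimethylsilyl)hept-6-yn-2-ol, via Grignard reagent 11 (not isolated)
Conditions: Mg, THF, rt to 40 °C; then CuI (10 mol %), 10, −30 to 0 °C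
Reagents that add atoms: none
Why: Copper-catalysed Grignard opening of a terminal epoxide by SN2 attack at the unsubstituted carbon, so the stereocentre of 10 is untouched and becomes the (R)-carbinol of the side chain.

Step 6
Reactants: 12 (R)-7-(trimethylsilyl)hept-6-yn-2-ol
Product: 13 (R)-2-(tert-butyldimethylsilyloxy)-7-(trimethylsilyl)hept-6-yne
Conditions: TBSCl, imidazole, DMF, rt
Reagents that add atoms: tert-butylchlorodimethylsilane CC(C)(C)[Si](C)(C)Cl
Why: Standard silylation of an unhindered secondary alcohol without change at the stereocentre.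

Step 7
Reactants: 13 silyl ether
Product: 14 (R)-6-(tert-butyldimethylsilyloxy)hept-1-yne
Conditions: K2CO3 (0.2 equiv), MeOH, rt
Reagents that add atoms: none
Why: Base-catalysed methanolysis cleaves the alkynyl C–Si bond selectively, and the silyl ether is inert to these conditions.

Step 8
Reactants: 14 terminal alkyne
Product: 16 (1E,6R)-6-(tert-butyldimethylsilyloxy)-1-iodohept-1-ene, via alkenylzirconocene chloride 15 (not isolated)
Conditions: Cp2Zr(H)Cl (1.3 equiv), THF, rt; then I2, 0 °C
Reagents that add atoms: iodine I-I
Why: Hydrozirconation adds Zr–H syn with zirconium on the terminal carbon, and iodinolysis proceeds with retention, so the E-alkenyl iodide should result.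

Step 9
Reactants: 16 (E)-alkenyl iodide; 17 tert-butyldimethyl(prop-2-ynyloxy)silane
Product: 18 (4E,9R)-1,9-bis(tert-butyldimethylsilyloxy)dec-4-en-2-yne
Conditions: PdCl2(PPh3)2 (3 mol %), CuI (6 mol %), Et3N, THF, rt
Reagents that add atoms: none
Why: Sonogashira coupling of an alkenyl iodide with a terminal alkyne proceeds with retention of the alkene geometry and tolerates silyl ethers.

Step 10
Reactants: 18 enyne; 8 formyl ester
Product: 21 tert-butyl (2E)-4-{(4R,5S,6R)-2-[(1E,6R)-6-(tert-butyldimethylsilyloxy)hept-1-enyl]-3-(tert-butyldimethylsilyloxymethyl)-4-hydroxy-1-oxo-5-(triethylsilyloxy)cyclohex-2-en-6-yl}-2-methylbut-2-enoate, via titanacyclopropene 19 (not isolated), via oxatitanacyclopentene 20 (not isolated)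
Conditions: 18 (1.2 equiv), Ti(OiPr)4 (1.3 equiv), iPrMgCl (2.6 equiv), Et2O, −78 to −45 °C; then 8 (1.0 equiv), −78 to −40 °C; then −40 to 0 °C; pH 7 buffer
Reagents that add atoms: none
Why: Proposed new method: iPrMgCl reduces Ti(OiPr)4 to the divalent-titanium propene complex, whose propene is displaced by the alkyne of 18 to give titanacyclopropene 19, a cis-vicinal vinyl dianion equivalent; the aldehyde of 8 inserts into the Ti–C3 bond (C3–C4 bond, oxatitanacyclopentene 20), and on warming the C1 ester carbonyl binds to the same titanium, the remaining Ti–C2 bond adds to it with retention at C2 and methoxide leaves (C1–C2 bond). The closest known reaction types are the titanium-mediated annulation of internal alkynes with 1,4-diketones, in which both alkyne carbons add to the two carbonyl groups, and the intramolecular nucleophilic acyl substitution of alkenyltitanium species on esters; new is their union on a 4-oxobutanoate, so that a 4-hydroxycyclohex-2-enone results directly. The one ring that forms, the six-membered carbocycle, closes by a 6-exo-trig addition–elimination at C1, and the cis placement of titanium and C4 on the C2=C3 bond of 20 is exactly the geometry the endocyclic alkene needs. C4 is the only new stereocentre and is set in the aldehyde insertion by the adjacent C5 centre under polar Felkin–Anh control (non-chelating silyloxy group antiperiplanar to the incoming C3), which gives the 4,5-anti open-chain relation, that is the cis-diol (4R) of the ring, while C5 and C6 are carried over unchanged from 8. Regioselectivity should come from the alkenyl group, which stabilises the adjacent C2–Ti bond and leaves the C3–Ti bond to react first, and chemoselectivity from the order aldehyde, then methyl ester, then hindered conjugated tert-butyl ester, attack on which would also require a seven-membered ring. Staying at or below −40 °C until 8 is consumed should hold back β-elimination of the propargylic silyloxy group from 19, and if the C4 titanium alkoxide lactonises onto C1 first, the γ-lactone still lies under the C2–Ti bond as an acyl donor.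

Step 11
Reactants: 21 protected cyclohexenone
Product: 22 pestallic acid I
Conditions: TFA/H2O (9:1), CH2Cl2, 0 °C to rt
Reagents that add atoms: none
Why: Global acidolysis: the three silyl ethers are hydrolysed and the tert-butyl ester loses isobutene under one set of non-basic conditions, which should leave the base-sensitive C6 centre and the β-hydroxy ketone untouched.

Compound list
1 | dimethyl (S)-malate | COC(=O)C[C@H](O)C(=O)OC | starting material
2 | allyl bromide | C=CCBr | starting material
3 | dilithio alkoxide enolate of 1 | [Li+].[Li+].COC([O-])=C[C@H]([O-])C(=O)OC | intermediate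
4 | dimethyl (2S,3R)-3-allyl-2-hydroxybutanedioate | C=CC[C@H]([C@H](O)C(=O)OC)C(=O)OC | intermediate
5 | tert-butyl methacrylate | C=C(C)C(=O)OC(C)(C)C | starting material
6 | dimethyl (2S,3R)-3-[(2E)-4-tert-butoxy-3-methyl-4-oxobut-2-enyl]-2-hydroxybutanedioate | C/C(=C\C[C@H]([C@H](O)C(=O)OC)C(=O)OC)C(=O)OC(C)(C)C | intermediate
7 | dimethyl (2S,3R)-3-[(2E)-4-tert-butoxy-3-methyl-4-oxobut-2-enyl]-2-(triethylsilyloxy)butanedioate | C/C(=C\C[C@H]([C@H](O[Si](CC)(CC)CC)C(=O)OC)C(=O)OC)C(=O)OC(C)(C)C | intermediate
8 | 1-tert-butyl 6-methyl (2E,5R)-2-methyl-5-[(1S)-2-oxo-1-(triethylsilyloxy)ethyl]hex-2-enedioate | C/C(=C\C[C@H]([C@H](O[Si](CC)(CC)CC)C=O)C(=O)OC)C(=O)OC(C)(C)C | intermediate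
9 | (4-bromobut-1-ynyl)trimethylsilane | C[Si](C)(C)C#CCCBr | starting material
10 | (R)-propylene oxide | C[C@@H]1CO1 | starting material
11 | [4-(trimethylsilyl)but-3-ynyl]magnesium bromide | C[Si](C)(C)C#CCC[Mg]Br | intermediate
12 | (R)-7-(trimethylsilyl)hept-6-yn-2-ol | C[C@@H](O)CCCC#C[Si](C)(C)C | intermediate
13 | (R)-2-(tert-butyldimethylsilyloxy)-7-(trimethylsilyl)hept-6-yne | C[C@@H](O[Si](C)(C)C(C)(C)C)CCCC#C[Si](C)(C)C | intermediate
14 | (R)-6-(tert-butyldimethylsilyloxy)hept-1-yne | C[C@@H](O[Si](C)(C)C(C)(C)C)CCCC#C | intermediate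
15 | chloro[(1E,6R)-6-(tert-butyldimethylsilyloxy)hept-1-enyl]zirconocene | C[C@@H](O[Si](C)(C)C(C)(C)C)CCC/C=C/[Zr](Cl)(C1C=CC=C1)C1C=CC=C1 | intermediate
16 | (1E,6R)-6-(tert-butyldimethylsilyloxy)-1-iodohept-1-ene | C[C@@H](O[Si](C)(C)C(C)(C)C)CCC/C=C/I | intermediate
17 | tert-butyldimethyl(prop-2-ynyloxy)silane | C#CCO[Si](C)(C)C(C)(C)C | starting material
18 | (4E,9R)-1,9-bis(tert-butyldimethylsilyloxy)dec-4-en-2-yne | C[C@@H](O[Si](C)(C)C(C)(C)C)CCC/C=C/C#CCO[Si](C)(C)C(C)(C)C | intermediate
19 | diisopropoxytitanacyclopropene of 18 (Ti bound to C2 and C3) | CC(C)O[Ti]1(OC(C)C)C(CO[Si](C)(C)C(C)(C)C)=C1/C=C/CCC[C@@H](C)O[Si](C)(C)C(C)(C)C | intermediate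
20 | diisopropoxy-oxatitanacyclopentene (ring Ti–O–C4–C3=C2) | CC(C)O[Ti]1(OC(C)C)O[C@@H]([C@@H](O[Si](CC)(CC)CC)[C@@H](C/C=C(\C)C(=O)OC(C)(C)C)C(=O)OC)C(CO[Si](C)(C)C(C)(C)C)=C1/C=C/CCC[C@@H](C)O[Si](C)(C)C(C)(C)C | intermediate
21 | protected (4R,5S,6R)-4-hydroxycyclohexenone, tert-butyl ester, tris(silyl ether) | C/C(=C\C[C@H]1C(=O)C(/C=C/CCC[C@@H](C)O[Si](C)(C)C(C)(C)C)=C(CO[Si](C)(C)C(C)(C)C)[C@@H](O)[C@H]1O[Si](CC)(CC)CC)C(=O)OC(C)(C)C | intermediate
22 | pestallic acid I | C/C(=C\C[C@H]1C(=O)C(/C=C/CCC[C@@H](C)O)=C(CO)[C@@H](O)[C@H]1O)C(=O)O | target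

Total step count: 11. Longest linear sequence: 7 (steps 5 to 11).

Steps most likely to fail

1. Step 10. The second bond formation may stall, so that the C2–Ti bond is only protonated on work-up. The aldehyde may insert at the wrong alkyne carbon or with poor facial selectivity. The propargylic silyloxy group may be lost from the alkyne complex by β-elimination.
Fallback: the two bonds are made in separate flasks by known chemistry. It sets out from 18 and 8 and comes back at 21. The coupling is run as in step 10 up to oxatitanacyclopentene 20, which is kept at −40 °C and cleaved with iodine. This is the known iodinolysis of such titanacycles, with retention at C2, and gives the open-chain C2-iodo dienol F1. Iodine–magnesium exchange follows with iPrMgCl·LiCl (2.2 equiv, THF, −40 °C); the first equivalent deprotonates the C4 hydroxyl. The resulting alkenylmagnesium acylates itself on the C1 methyl ester and gives 21.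

2. Step 4. The hydride may attack the other methyl ester as well, or the aldehyde may be over-reduced, so that the two ends of the malate chain are not differentiated.
Fallback: it sets out from 6 and comes back at 8.
- Hydroxyl-directed reduction of the α-hydroxy ester (BH3·SMe2, catalytic NaBH4, THF, 0 °C to rt) gives the 1,2-diol F2.
- TESCl and imidazole convert F2 into the bis(triethylsilyl) ether F3.
- Swern conditions (oxalyl chloride, DMSO, Et3N, −78 to −40 °C) oxidise only the primary triethylsilyl ether directly to the aldehyde 8. No free γ-hydroxy ester that could lactonise appears on the way.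

3. Step 11. Protic acid may cause loss of the C5 hydroxyl by β-elimination followed by aromatisation, or cleavage of the hindered groups may stay incomplete.
Fallback: ester cleavage and desilylation are separated and no strong protic acid is used. It sets out from 21 and comes back at 22. TMSOTf and 2,6-lutidine (CH2Cl2, 0 °C) convert the tert-butyl ester into a silyl ester with loss of isobutene. Aqueous work-up hydrolyses the silyl ester and the transient C4 trimethylsilyl ether to the tris(silyl ether) carboxylic acid F4. HF·pyridine buffered with pyridine (THF, 0 °C) then removes the three silyl ethers and gives 22.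

Further compounds
F1 | step 10 | open-chain C2-iodo dienol (C3–C4 coupled, iodine on C2 cis to C4, 4R) | O[C@@H]([C@@H](O[Si](CC)(CC)CC)[C@@H](C/C=C(\C)C(=O)OC(C)(C)C)C(=O)OC)/C(CO[Si](C)(C)C(C)(C)C)=C(\I)/C=C/CCC[C@@H](C)O[Si](C)(C)C(C)(C)C
F2 | step 4 | 1-tert-butyl 6-methyl (2E,5R)-5-[(1S)-1,2-dihydroxyethyl]-2-methylhex-2-enedioate | C/C(=C\C[C@H]([C@H](O)CO)C(=O)OC)C(=O)OC(C)(C)C
F3 | step 4 | 1-tert-butyl 6-methyl (2E,5R)-5-[(1S)-1,2-bis(triethylsilyloxy)ethyl]-2-methylhex-2-enedioate | C/C(=C\C[C@H]([C@H](O[Si](CC)(CC)CC)CO[Si](CC)(CC)CC)C(=O)OC)C(=O)OC(C)(C)C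
F4 | step 11 | tris(silyl ether) of pestallic acid I with free carboxylic acid | C/C(=C\C[C@H]1C(=O)C(/C=C/CCC[C@@H](C)O[Si](C)(C)C(C)(C)C)=C(CO[Si](C)(C)C(C)(C)C)[C@@H](O)[C@H]1O[Si](CC)(CC)CC)C(=O)O
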